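The upper pyranone ring (O1, C2, C3, C4, C4a, C8a) is a β-aryloxy ketone, and its C3 carries one enolisable hydrogen and C8'' of an intact (2R,3R)-taxifolin unit. The route exploits this by disconnecting O1–C2. The precursor is an α-(taxifolin-8-yl)-2'-hydroxychalcone in which every hydroxyl except the 2'-phenol of upper ring A is benzylated. In one operation a cinchona thiourea closes the ring by oxa-Michael addition, sets C2 under catalyst control and lets C3 relax to the 2,3-trans arrangement. The chalcone is built from 8-bromotaxifolin pentabenzyl ether, a phloroacetophenone silyl enol ether and 3,4-bis(benzyloxy)benzaldehyde, with the 2'-phenol masked as a MOM ether until just before cyclisation.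

Key step: step 10

Remark: the target string was checked as 2S,3R in the upper half and 2R,3R in the lower half, both 2,3-trans; no structure needed correction.
Remark: benzyl ethers are used on all hydroxyls that stay protected, because the chelated 5''-OH of taxifolin can be benzylated with K2CO3 without the strong base that opens the flavanonol ring, and one neutral hydrogenolysis then ends the route.
Remark: the 2'-phenol is kept as a MOM ether through the amine-mediated condensation, where a free phenol would close the ring without stereocontrol, and the enolate coupling is run without strong base to spare C2'' and C3''.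
Assumption: the sense of induction of cinchona thioureas on α-aryl chalcones is unknown; the catalyst pseudoenantiomer is chosen by a trial run to deliver the drawn configuration.

Step 1
Reactants: 1 (+)-taxifolin
Product: 2 (2R,3R)-5,7,3',4'-tetra-O-benzyltaxifolin
Conditions: BnBr (4.5 equiv), K2CO3, DMF, rt, argon
Reagents that add atoms: benzyl bromide, BrCc1ccccc1
Why: Williamson etherification of the four phenols with carbonate is established for taxifolin; the weak base leaves C2 and C3 alone once the 4'-phenol is capped, and the secondary 3-OH does not react.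

Step 2
Reactants: 2 (2R,3R)-5,7,3',4'-tetra-O-benzyltaxifolin
Product: 3 (2R,3R)-3,5,7,3',4'-penta-O-benzyltaxifolin
Conditions: BnBr, Ag2O, DMF, 4 Å MS, rt, dark
Reagents that add atoms: benzyl bromide, BrCc1ccccc1
Why: Purdie-type silver oxide alkylation benzylates the acidic α-ketol hydroxyl without forming a free alkoxide or enolate, so the (2R,3R) centres are not disturbed.

Step 3
Reactants: 3 (2R,3R)-3,5,7,3',4'-penta-O-benzyltaxifolin
Product: 4 (2R,3R)-8-bromo-3,5,7,3',4'-penta-O-benzyltaxifolin
Conditions: NBS (1.0 equiv), MeCN–CH2Cl2, 0 °C to rt, dark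
Reagents that add atoms: N-bromosuccinimide, O=C1CCC(=O)N1Br
Why: Electrophilic aromatic bromination of the trioxygenated ring A goes to C8, flanked by one benzyloxy group and the ring oxygen, as is general for 5,7-di-O-alkyl flavonoids, while one equivalent in the dark avoids the 6,8-dibromide, the less activated ring B and benzylic positions.

Step 4
Reactants: 5 2,4,6-trihydroxyacetophenone
Product: 6 1-[2,4-bis(benzyloxy)-6-hydroxyphenyl]ethanone
Conditions: BnBr (2.1 equiv), K2CO3, DMF, rt
Reagents that add atoms: benzyl bromide, BrCc1ccccc1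
Why: Williamson etherification; the hydroxyl chelated to the acetyl carbonyl is the least reactive and stays free with two equivalents of bromide.

Step 5
Reactants: 6 1-[2,4-bis(benzyloxy)-6-hydroxyphenyl]ethanone
Product: 7 1-[2,4-bis(benzyloxy)-6-(methoxymethoxy)phenyl]ethanone
Conditions: NaH, MOMCl, DMF, 0 °C to rt
Reagents that add atoms: chloromethyl methyl ether, COCCl
Why: O-alkylation of the sodium phenoxide (Williamson-type acetal formation) gives a base-stable mask that acid can later remove in the presence of benzyl ethers.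

Step 6
Reactants: 7 1-[2,4-bis(benzyloxy)-6-(methoxymethoxy)phenyl]ethanone
Product: 8 {1-[2,4-bis(benzyloxy)-6-(methoxymethoxy)phenyl]ethenyloxy}trimethylsilane
Conditions: LiN(SiMe3)2, Me3SiCl, THF, –78 °C; non-aqueous work-up
Reagents that add atoms: chlorotrimethylsilane, C[Si](C)(C)Cl
Why: Kinetic enolisation of the methyl ketone with in situ O-silylation gives the only possible silyl enol ether, since no other acidic C–H is present.

Step 7
Reactants: 4 (2R,3R)-8-bromo-3,5,7,3',4'-penta-O-benzyltaxifolin; 8 {1-[2,4-bis(benzyloxy)-6-(methoxymethoxy)phenyl]ethenyloxy}trimethylsilane (1.5 equiv)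
Product: 10 deoxybenzoin 1-[2,4-bis(benzyloxy)-6-(methoxymethoxy)phenyl]-2-[(2R,3R)-penta-O-benzyltaxifolin-8-yl]ethanone, via tributylstannyl enolate 9 (not isolated)
Conditions: Pd(OAc)2 (5 mol%), P(t-Bu)3 (10 mol%), Bu3SnF, CsF, toluene, 85 °C
Reagents that add atoms: none
Why: Palladium-catalysed arylation of a ketone silyl enol ether through its tin enolate (Kuwajima–Urabe coupling in its fluoride-promoted trialkylphosphine form) makes the C8''–CH2 bond without strong base, so the enolisable C3''–H and the ring-opening-prone lower pyranone are spared, the bulky electron-rich phosphine copes with the doubly ortho-substituted bromide, and CsF returns the tin bromide to Bu3SnF.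

Step 8
Reactants: 10 deoxybenzoin 1-[2,4-bis(benzyloxy)-6-(methoxymethoxy)phenyl]-2-[(2R,3R)-penta-O-benzyltaxifolin-8-yl]ethanone; 11 3,4-bis(benzyloxy)benzaldehyde
Product: 12 (E)-1-[2,4-bis(benzyloxy)-6-(methoxymethoxy)phenyl]-3-[3,4-bis(benzyloxy)phenyl]-2-[(2R,3R)-penta-O-benzyltaxifolin-8-yl]prop-2-en-1-one
Conditions: piperidine, AcOH, toluene, reflux, Dean–Stark
Reagents that add atoms: none
Why: Knoevenagel-type condensation in which the benzylic α-keto methylene, far more acidic than C3''–H, adds to the piperidinium ion of the aldehyde and loses amine to give the enone, expected mainly as the (E) isomer with the acyl group trans to the new aryl group, while the MOM ether keeps the upper ring-A oxygen from adding to the enone without control.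

Step 9
Reactants: 12 (E)-1-[2,4-bis(benzyloxy)-6-(methoxymethoxy)phenyl]-3-[3,4-bis(benzyloxy)phenyl]-2-[(2R,3R)-penta-O-benzyltaxifolin-8-yl]prop-2-en-1-one
Product: 13 (E)-1-[2,4-bis(benzyloxy)-6-hydroxyphenyl]-3-[3,4-bis(benzyloxy)phenyl]-2-[(2R,3R)-penta-O-benzyltaxifolin-8-yl]prop-2-en-1-one
Conditions: HCl (1 M) in MeOH–THF, 0 °C to rt; NaHCO3 quench; used without delay
Reagents that add atoms: none
Why: Acid-catalysed acetal solvolysis removes the only acetal in the molecule, the aryl MOM ether ortho to the ketone, while benzyl ethers are inert and cold dilute acid does not close 2'-hydroxychalcones.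

Step 10
Reactants: 13 (E)-1-[2,4-bis(benzyloxy)-6-hydroxyphenyl]-3-[3,4-bis(benzyloxy)phenyl]-2-[(2R,3R)-penta-O-benzyltaxifolin-8-yl]prop-2-en-1-one
Product: 14 nona-O-benzyl ether of the target, (2S,3R)-5,7-bis(benzyloxy)-2-[3,4-bis(benzyloxy)phenyl]-3-[(2R,3R)-penta-O-benzyltaxifolin-8-yl]chroman-4-one
Conditions: quinidine- or quinine-derived 9-epi-thiourea 1-[3,5-bis(trifluoromethyl)phenyl]-3-(6'-methoxycinchonan-9-yl)thiourea (20 mol%, used as whichever pseudoenantiomer delivers the 2S centre), toluene, 4 Å MS, –20 to 0 °C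
Reagents that add atoms: none
Why: Proposed new method: the quinuclidine nitrogen takes the proton of the single free phenol (2'-OH of upper ring A) while the thiourea N–H pair binds the C4 carbonyl, and the phenoxide adds to the β-carbon (future C2) to form O1–C2; the closest known reaction is the cinchona-thiourea-catalysed intramolecular oxa-Michael cyclisation of 2'-hydroxychalcones and their α-carboxylate analogues to flavanones, which has not been shown for α-aryl chalcones. The upper pyranone ring closes in a 6-endo-trig mode. C2 is controlled by the catalyst, which must deliver the phenoxide to the enone face that gives 2S against whatever bias the remote (2R,3R) lower half exerts, so the step needs diastereoface selectivity at C2. C3 is set when the enol is protonated and relaxes under the same amine to the 2,3-trans diequatorial (3R) arrangement, the thermodynamic one for 2,3-diarylchromanones. The substrate secures chemoselectivity and driving force: only one hydroxyl is free, the 6'-benzyloxy group twists the ketone out of its chelated planar form so the closed ring is favoured, and the low temperature keeps retro-oxa-Michael opening from eroding the kinetic choice at C2.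

Step 11
Reactants: 14 nona-O-benzyl ether of the target
Product: 15 (2S,3R)-2-(3,4-dihydroxyphenyl)-5,7-dihydroxy-3-[(2R,3R)-2-(3,4-dihydroxyphenyl)-3,5,7-trihydroxy-4-oxochroman-8-yl]chroman-4-one (EANPDB:THYM_00006)
Conditions: H2 (1 atm), Pd(OH)2/C, THF–MeOH, rt; filtration, reversed-phase purification
Reagents that add atoms: none
Why: Hydrogenolysis of the nine benzyl ethers over palladium under neutral conditions frees all hydroxyls at once and avoids the acid or base that could epimerise C2, C3, C2'' or C3'', and the electron-rich aryl ketones should not be reduced at room temperature and ambient pressure.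

Compound list
1 | (+)-taxifolin, (2R,3R) | Oc1cc(O)c2c(c1)O[C@H](c1ccc(O)c(O)c1)[C@@H](O)C2=O | starting material
2 | (2R,3R)-5,7-bis(benzyloxy)-2-[3,4-bis(benzyloxy)phenyl]-3-hydroxychroman-4-one | c1ccccc1COc1cc(OCc3ccccc3)c2c(c1)O[C@H](c1ccc(OCc3ccccc3)c(OCc3ccccc3)c1)[C@@H](O)C2=O | intermediate
3 | (2R,3R)-3,5,7-tris(benzyloxy)-2-[3,4-bis(benzyloxy)phenyl]chroman-4-one | c1ccccc1COc1cc(OCc3ccccc3)c2c(c1)O[C@H](c1ccc(OCc3ccccc3)c(OCc3ccccc3)c1)[C@@H](OCc3ccccc3)C2=O | intermediate
4 | (2R,3R)-3,5,7-tris(benzyloxy)-2-[3,4-bis(benzyloxy)phenyl]-8-bromochroman-4-one | c1ccccc1COc1cc(OCc3ccccc3)c2c(c1Br)O[C@H](c1ccc(OCc3ccccc3)c(OCc3ccccc3)c1)[C@@H](OCc3ccccc3)C2=O | intermediate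
5 | 2,4,6-trihydroxyacetophenone | CC(=O)c1c(O)cc(O)cc1O | starting material
6 | 1-[2,4-bis(benzyloxy)-6-hydroxyphenyl]ethanone | CC(=O)c1c(O)cc(OCc2ccccc2)cc1OCc1ccccc1 | intermediate
7 | 1-[2,4-bis(benzyloxy)-6-(methoxymethoxy)phenyl]ethanone | CC(=O)c1c(OCOC)cc(OCc2ccccc2)cc1OCc1ccccc1 | intermediate
8 | {1-[2,4-bis(benzyloxy)-6-(methoxymethoxy)phenyl]ethenyloxy}trimethylsilane | C=C(O[Si](C)(C)C)c1c(OCOC)cc(OCc2ccccc2)cc1OCc1ccccc1 | intermediate
9 | tributyl{1-[2,4-bis(benzyloxy)-6-(methoxymethoxy)phenyl]ethenyloxy}stannane (tin enolate, not isolated) | C=C(O[Sn](CCCC)(CCCC)CCCC)c1c(OCOC)cc(OCc2ccccc2)cc1OCc1ccccc1 | intermediate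
10 | 1-[2,4-bis(benzyloxy)-6-(methoxymethoxy)phenyl]-2-{(2R,3R)-3,5,7-tris(benzyloxy)-2-[3,4-bis(benzyloxy)phenyl]-4-oxochroman-8-yl}ethanone | O=C(Cc1c(OCc3ccccc3)cc(OCc3ccccc3)c2c1O[C@H](c1ccc(OCc3ccccc3)c(OCc3ccccc3)c1)[C@@H](OCc3ccccc3)C2=O)c1c(OCOC)cc(OCc2ccccc2)cc1OCc1ccccc1 | intermediate
11 | 3,4-bis(benzyloxy)benzaldehyde | O=Cc1ccc(OCc2ccccc2)c(OCc2ccccc2)c1 | starting material
12 | (E)-1-[2,4-bis(benzyloxy)-6-(methoxymethoxy)phenyl]-3-[3,4-bis(benzyloxy)phenyl]-2-{(2R,3R)-3,5,7-tris(benzyloxy)-2-[3,4-bis(benzyloxy)phenyl]-4-oxochroman-8-yl}prop-2-en-1-one | O=C(c1c(OCOC)cc(OCc2ccccc2)cc1OCc1ccccc1)/C(=C/c1ccc(OCc2ccccc2)c(OCc2ccccc2)c1)c1c(OCc3ccccc3)cc(OCc3ccccc3)c2c1O[C@H](c1ccc(OCc3ccccc3)c(OCc3ccccc3)c1)[C@@H](OCc3ccccc3)C2=O | intermediate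
13 | (E)-1-[2,4-bis(benzyloxy)-6-hydroxyphenyl]-3-[3,4-bis(benzyloxy)phenyl]-2-{(2R,3R)-3,5,7-tris(benzyloxy)-2-[3,4-bis(benzyloxy)phenyl]-4-oxochroman-8-yl}prop-2-en-1-one (key-step precursor) | O=C(c1c(O)cc(OCc2ccccc2)cc1OCc1ccccc1)/C(=C/c1ccc(OCc2ccccc2)c(OCc2ccccc2)c1)c1c(OCc3ccccc3)cc(OCc3ccccc3)c2c1O[C@H](c1ccc(OCc3ccccc3)c(OCc3ccccc3)c1)[C@@H](OCc3ccccc3)C2=O | intermediate
14 | (2S,3R)-5,7-bis(benzyloxy)-2-[3,4-bis(benzyloxy)phenyl]-3-{(2R,3R)-3,5,7-tris(benzyloxy)-2-[3,4-bis(benzyloxy)phenyl]-4-oxochroman-8-yl}chroman-4-one (key-step product) | O=C1c2c(OCc3ccccc3)cc(OCc3ccccc3)cc2O[C@H](c2ccc(OCc3ccccc3)c(OCc3ccccc3)c2)[C@H]1c1c(OCc3ccccc3)cc(OCc3ccccc3)c2c1O[C@H](c1ccc(OCc3ccccc3)c(OCc3ccccc3)c1)[C@@H](OCc3ccccc3)C2=O | intermediate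
15 | (2S,3R)-2-(3,4-dihydroxyphenyl)-5,7-dihydroxy-3-[(2R,3R)-2-(3,4-dihydroxyphenyl)-3,5,7-trihydroxy-4-oxochroman-8-yl]chroman-4-one | O=C1c2c(O)cc(O)cc2O[C@H](c2ccc(O)c(O)c2)[C@H]1c1c(O)cc(O)c2c1O[C@H](c1ccc(O)c(O)c1)[C@@H](O)C2=O | target

Total step count: 11.
Longest linear sequence: 8 steps (1, 2, 3, 7, 8, 9, 10, 11 from taxifolin). The acetophenone branch (4, 5, 6) joins at step 7 and is equally long.

Steps most likely to fail

1. Step 10 (new method). The catalyst may fail to override the facial bias of the lower half at C2, reversible ring opening may erode the kinetic preference, or the crowded trisubstituted enone may close too slowly. The fallback uses known chemistry and sets out from 13. An achiral amine (piperidine, EtOH–THF, 40 °C) closes the ring, as in the second stage of the classical piperidine route from 2-hydroxydeoxybenzoins and aryl aldehydes to trans-2,3-diarylchromanones. Thermodynamic control should give the two 2,3-trans compounds, 14 and the (2R,3S) upper-ring diastereomer F1. They are diastereomers because of the (2R,3R) lower half and would be separated by preparative HPLC. F1 is returned to the same base, where ring opening to 13 and reclosure restore the mixture. The route is rejoined at 14.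

2. Step 7. Oxidative addition and transmetalation at the doubly ortho-substituted C8 may be slow, so that the enol ether is protodesilylated and the bromide reduced instead of coupled. The fallback reverses the polarity of the two partners. Bromide 4 is converted by Miyaura borylation (B2pin2, KOAc, PdCl2(dppf), dioxane, 90 °C) into the 8-pinacolboronate F2. Silyl enol ether 8 is brominated (NBS, THF, –78 °C) to the phenacyl bromide F3. F2 and F3 are then joined by Suzuki–Miyaura coupling of an α-bromo ketone (Pd(OAc)2, P(o-tol)3, KF, THF, 50 °C), a coupling developed for sterically demanding arylboron reagents. The route is rejoined at 10.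

3. Step 8. Condensation at the methylene crowded by two 2,6-disubstituted aryl groups may stall, or the alkene may form as an E/Z mixture. The fallback is a two-stage aldol route setting out from 10. LiN(SiMe3)2 (1.0 equiv, THF, –78 °C) removes one of the acidic methylene protons, which are far more acidic than C3''–H, and the enolate adds to aldehyde 11 to give the β-hydroxy ketone F4. MsCl and Et3N (CH2Cl2, 0 °C) give the mesylate F5, which eliminates under excess Et3N at rt to the enone. The route is rejoined at 12.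

Further compounds
F1 | step 10 | (2R,3S)-5,7-bis(benzyloxy)-2-[3,4-bis(benzyloxy)phenyl]-3-{(2R,3R)-3,5,7-tris(benzyloxy)-2-[3,4-bis(benzyloxy)phenyl]-4-oxochroman-8-yl}chroman-4-one | O=C1c2c(OCc3ccccc3)cc(OCc3ccccc3)cc2O[C@@H](c2ccc(OCc3ccccc3)c(OCc3ccccc3)c2)[C@@H]1c1c(OCc3ccccc3)cc(OCc3ccccc3)c2c1O[C@H](c1ccc(OCc3ccccc3)c(OCc3ccccc3)c1)[C@@H](OCc3ccccc3)C2=O
F2 | step 7 | (2R,3R)-3,5,7-tris(benzyloxy)-2-[3,4-bis(benzyloxy)phenyl]-8-(4,4,5,5-tetramethyl-1,3,2-dioxaborolan-2-yl)chroman-4-one | c1ccccc1COc1cc(OCc3ccccc3)c2c(c1B4OC(C)(C)C(C)(C)O4)O[C@H](c1ccc(OCc3ccccc3)c(OCc3ccccc3)c1)[C@@H](OCc3ccccc3)C2=O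
F3 | step 7 | 2-bromo-1-[2,4-bis(benzyloxy)-6-(methoxymethoxy)phenyl]ethanone | BrCC(=O)c1c(OCOC)cc(OCc2ccccc2)cc1OCc1ccccc1
F4 | step 8 | 1-[2,4-bis(benzyloxy)-6-(methoxymethoxy)phenyl]-3-[3,4-bis(benzyloxy)phenyl]-3-hydroxy-2-{(2R,3R)-3,5,7-tris(benzyloxy)-2-[3,4-bis(benzyloxy)phenyl]-4-oxochroman-8-yl}propan-1-one (mixture at the two new centres) | O=C(c1c(OCOC)cc(OCc2ccccc2)cc1OCc1ccccc1)C(C(O)c1ccc(OCc2ccccc2)c(OCc2ccccc2)c1)c1c(OCc3ccccc3)cc(OCc3ccccc3)c2c1O[C@H](c1ccc(OCc3ccccc3)c(OCc3ccccc3)c1)[C@@H](OCc3ccccc3)C2=O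
F5 | step 8 | methanesulfonate of F4 (mixture at the two new centres) | O=C(c1c(OCOC)cc(OCc2ccccc2)cc1OCc1ccccc1)C(C(OS(C)(=O)=O)c1ccc(OCc2ccccc2)c(OCc2ccccc2)c1)c1c(OCc3ccccc3)cc(OCc3ccccc3)c2c1O[C@H](c1ccc(OCc3ccccc3)c(OCc3ccccc3)c1)[C@@H](OCc3ccccc3)C2=O
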